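## Retrosynthetic overview

- **Numbering and strategic feature.** The ring runs C1 (stereocentre)–C2H2–C3H=C4(CO2H)–C5…C14, and the side chain is C15(=C16H2)CH2CH2CH=CMe2. The strategy rests on the 1,5-diene C16=C15–C1–C2–C3=C4. It leads from the exocyclic methylene through the stereocentre into the carboxyl-bearing alkene of the 14-membered carbocycle.
- **Key disconnections.** A retro-Cope shift (C1–C2 opened, C4–C16 closed) gives a 14-membered carbocycle with an alpha-vinyl quaternary C4. A retro-Ireland–Claisen shift (C4–C16 opened, C1–O closed) then gives a 14-membered lactone. In it the target's own carboxyl group esterifies an oxygen on C1, so the lactone is an isomer of the target.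
- **Ring order.** One macrolactonisation (acyl carbon to O on C1) makes the 14-membered lactone. The first shift replaces the ring segment C(=O)–O by C16–C15, and the second replaces C16–C15 by C3–C2. The ring size stays at 14 throughout.
- **Chain assembly.** The seco acid is built linearly:
  - C9–C10 from neryl bromide and the silylpropyne anion (Z C11=C12 comes from nerol);
  - C6–C7 by syn methylalumination and oxirane opening (E C7=C8);
  - C4–C5 by alkylation of the crotonate dienolate;
  - C1–C15 by asymmetric Ni/Cr alkenylation, which sets the only stereocentre that is carried forward.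

Key step: step 15

Assumption: the antipode of the oxazoline–sulfonamide ligand that delivers the (R)-carbinol is identified by Mosher ester analysis of the first coupling product. C4 is carried as an unassigned epimer mixture until it is planarised.

## Route

Step 1
Reactants: 1 nerol
Product: 2 neryl bromide [(2Z)-1-bromo-3,7-dimethylocta-2,6-diene]
Conditions: PBr3 (0.4 equiv), Et2O, −10 → 0 °C, dark; used crude
Reagents that add atoms: phosphorus tribromide, BrP(Br)Br
Why: SN2-type displacement of the phosphite ester of a primary allylic alcohol at low temperature should keep the Z C11=C12 geometry and hold allylic transposition and cyclisation back.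

Step 2
Reactants: 2 neryl bromide; 3 1-(trimethylsilyl)propyne
Product: 5 (Z)-(6,10-dimethylundeca-5,9-dien-1-yn-1-yl)trimethylsilane, via 3-lithio-1-(trimethylsilyl)propyne 4 (not isolated)
Conditions: 3, n-BuLi, THF, −20 °C; then 2, −78 → 0 °C
Reagents that add atoms: none
Why: Propargylic lithiation followed by SN2 alkylation with the primary allylic bromide forms C9–C10, the silyl cap blocking the acetylenic terminus and favouring the propargyl over the allenyl mode of attack.

Step 3
Reactants: 5 silyl dienyne
Product: 6 (Z)-6,10-dimethylundeca-5,9-dien-1-yne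
Conditions: K2CO3 (cat.), MeOH, 23 °C
Reagents that add atoms: none
Why: Methoxide-induced protodesilylation of an alkynylsilane is fast and should leave both trisubstituted alkenes untouched.

Step 4
Reactants: 6 (Z)-dienyne; 7 oxirane
Product: 10 (3E,7Z)-homofarnesol [(3E,7Z)-4,8,12-trimethyltrideca-3,7,11-trien-1-ol], via alkenyldimethylalane 8 (not isolated), via lithium alkenylalanate 9 (not isolated)
Conditions: Me3Al, Cp2ZrCl2 (0.25 equiv), CH2Cl2, 0 → 23 °C; volatiles removed; n-BuLi, hexane–THF, −78 → 0 °C; 7, −30 → 23 °C; cold aq. HCl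
Reagents that add atoms: trimethylaluminium, C[Al](C)C
Why: Zr-catalysed syn methylalumination (Negishi carboalumination) puts CH3 on C8 and Al on C7 on the same side, which fixes the E C7=C8 bond, and the more nucleophilic alanate opens oxirane with retention of alkene geometry to form C6–C7.

Step 5
Reactants: 10 (3E,7Z)-homofarnesol
Product: 11 (3E,7Z)-homofarnesyl iodide [(3E,7Z)-1-iodo-4,8,12-trimethyltrideca-3,7,11-triene]
Conditions: I2, PPh3, imidazole, CH2Cl2, 0 °C
Reagents that add atoms: iodine, II
Why: Appel-type iodination of an unhindered primary alcohol proceeds by SN2 on the alkoxyphosphonium salt and does not touch the alkenes.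

Step 6
Reactants: 11 homofarnesyl iodide; 12 methyl crotonate
Product: 14 methyl (5E,9Z)-2-ethenyl-6,10,14-trimethylpentadeca-5,9,13-trienoate (C4 epimer mixture), via lithium dienolate 13 (not isolated)
Conditions: LDA, THF–DMPU, −78 °C, 12; then 11, −78 → −20 °C
Reagents that add atoms: none
Why: Deconjugative alpha-alkylation, in which gamma-deprotonation of the crotonate by the DMPU-solvated amide gives the dienolate that attacks the primary iodide through its alpha carbon, forms C4–C5 and leaves C2=C3 as a vinyl group, C4 arising without control because it is erased in step 14.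

Step 7
Reactants: 14 alpha-vinyl ester
Product: 15 terminal bromohydrin [methyl (5E,9Z)-13-bromo-2-ethenyl-14-hydroxy-6,10,14-trimethylpentadeca-5,9-dienoate]
Conditions: NBS (1.05 equiv), THF–H2O (to the cloud point), 0 °C
Reagents that add atoms: N-bromosuccinimide, O=C1CCC(=O)N1Br; water, O
Why: Terminal-selective bromohydrin formation of a polyene in a highly aqueous medium, where chain coiling leaves the isopropylidene end most exposed and the vinyl group is too electron-poor to compete, gives Markovnikov water attack and a new C–Br centre that is uncontrolled and vanishes in step 9.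

Step 8
Reactants: 15 bromohydrin
Product: 16 terminal epoxide [methyl (5E,9Z)-12-(3,3-dimethyloxiran-2-yl)-2-ethenyl-6,10-dimethyldodeca-5,9-dienoate]
Conditions: K2CO3, MeOH, 0 °C, short contact time
Reagents that add atoms: none
Why: Intramolecular Williamson closure of the alkoxide onto the adjacent C–Br is much faster than enolisation of the methyl ester when the reaction is kept cold and brief.

Step 9
Reactants: 16 terminal epoxide
Product: 17 C1 aldehyde [methyl (5E,9Z)-2-ethenyl-6,10-dimethyl-13-oxotrideca-5,9-dienoate]
Conditions: H5IO6, THF–Et2O, 0 °C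
Reagents that add atoms: none
Why: Periodic acid opens the trisubstituted epoxide to the glycol and cleaves it in the same flask (glycol cleavage), expelling acetone and exposing C1 as the aldehyde without affecting alkenes or ester.

Step 10
Reactants: 18 6-methylhept-5-en-2-one
Product: 20 6-methylhepta-1,5-dien-2-yl trifluoromethanesulfonate, via kinetic lithium enolate 19 (not isolated)
Conditions: LDA, THF, −78 °C (ketone added slowly); PhNTf2, −78 → 0 °C
Reagents that add atoms: N-phenylbis(trifluoromethanesulfonimide), O=S(=O)(C(F)(F)F)N(c1ccccc1)S(=O)(=O)C(F)(F)F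
Why: Irreversible kinetic deprotonation by the hindered amide takes place at the methyl group, and O-sulfonylation of that enolate gives the 1,1-disubstituted alkenyl triflate that carries C15 and C16.

Step 11
Reactants: 17 C1 aldehyde; 20 alkenyl triflate
Product: 21 methyl (5E,9Z,13R)-2-ethenyl-13-hydroxy-6,10,18-trimethyl-14-methylidenenonadeca-5,9,17-trienoate
Conditions: CrCl2 (10 mol %), chiral oxazoline–sulfonamide ligand (N-[2-(4-isopropyl-4,5-dihydrooxazol-2-yl)-6-methoxyphenyl]methanesulfonamide type, 11 mol %), 1,8-bis(dimethylamino)naphthalene (11 mol %), NiCl2(2,9-dimethyl-1,10-phenanthroline) (2 mol %), Mn, Cp2ZrCl2, LiCl, MeCN, 23 °C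
Reagents that add atoms: none
Why: In the catalytic asymmetric Nozaki–Hiyama–Kishi alkenylation zerovalent nickel inserts into the C–OTf bond and hands the alkenyl group to the chromium–sulfonamide complex, whose chiral pocket selects the aldehyde face and sets C1–O as R, while Mn restores divalent chromium, Cp2ZrCl2 releases the alkoxide and the ester stays inert.

Step 12
Reactants: 21 (R)-allylic alcohol ester
Product: 23 seco acid [(5E,9Z,13R)-2-ethenyl-13-hydroxy-6,10,18-trimethyl-14-methylidenenonadeca-5,9,17-trienoic acid], via trimethylstannyl ester 22 (not isolated)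
Conditions: Me3SnOH (6 equiv), ClCH2CH2Cl, 70–80 °C; cold dilute aq. HCl wash
Reagents that add atoms: trimethyltin hydroxide, C[Sn](C)(C)O
Why: Tin-hydroxide-mediated ester hydrolysis works under essentially neutral conditions, so the doubly activated C4–H is not enolised and the vinyl group should stay out of conjugation, which gives the later enolisation one constitutional starting point.

Step 13
Reactants: 23 seco acid
Product: 25 macrolactone [(6E,10Z,14R)-3-ethenyl-7,11-dimethyl-14-(6-methylhepta-1,5-dien-2-yl)-1-oxacyclotetradeca-6,10-dien-2-one], via mixed anhydride 24 (not isolated)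
Conditions: 2-methyl-6-nitrobenzoic anhydride (1.3 equiv), DMAP (excess), CH2Cl2, 23 °C, syringe-pump addition of 23, final about 1 mM
Reagents that add atoms: none
Why: In the Shiina mixed-anhydride macrolactonisation DMAP transfers the aliphatic acyl group of 24 to the C1 hydroxyl under pseudo-high dilution, closing the 14-membered ring with retention at C1 because the C1–O bond is never broken.

Step 14
Reactants: 25 macrolactone
Product: 27 silyl dienol ketene acetal [(2E,6E,10Z,14R)-2-(tert-butyldimethylsilyloxy)-3-ethenyl-7,11-dimethyl-14-(6-methylhepta-1,5-dien-2-yl)-1-oxacyclotetradeca-2,6,10-triene; C5 trans to the ring oxygen], via potassium dienolate 26 (not isolated)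
Conditions: TBSCl (3 equiv), KHMDS (1.5 equiv), THF–DMPU (4:1), −78 °C; cold pentane/pH 7 buffer wash, concentrated at ≤ 0 °C, used at once
Reagents that add atoms: tert-butyldimethylsilyl chloride, CC(C)(C)[Si](C)(C)Cl
Why: Kinetic enolisation and O-silylation (silyl ketene acetal formation) removes the allylic alpha proton of both C4 epimers, and of any ethylidene isomer through its gamma methyl, to one dienolate, the DMPU-solvated open transition state and the lower strain of a trans ring double bond both placing the sp3 carbon C5 away from the ring oxygen.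

Step 15
Reactants: 27 silyl dienol ketene acetal
Product: 30 target acid [(1(14)Z,4E,8Z,12R)-5,9-dimethyl-12-(6-methylhepta-1,5-dien-2-yl)cyclotetradeca-1(14),4,8-triene-1-carboxylic acid; 1R,3Z,7E,11Z in the overview numbering], via quaternary silyl ester 28 (not isolated), via conjugated silyl ester 29 (not isolated)
Conditions: degassed mesitylene (0.01 M, base-washed glass), 23 → 60 °C, then 165 °C; then AcOH–THF–H2O, 23 °C
Reagents that add atoms: none
Why: Proposed new method: on mild warming the array C4=C(OTBS)–O–C1–C15=C16 of 27 undergoes an Ireland–Claisen [3,3] shift (C4–C16 made, C1–O broken) to silyl ester 28, whose 1,5-diene C2=C3–C4–C16–C15=C1 undergoes a Cope [3,3] shift at higher temperature (C1–C2 made, C4–C16 broken), pulled downhill by loss of the quaternary centre, by ester conjugation and by the change of a vinyl plus a trisubstituted alkene into a conjugated trisubstituted plus a 1,1-disubstituted alkene, after which mild hydrolysis of 29 frees the acid. The nearest known reaction types are the Claisen-then-Cope sequence of allyl dienyl ethers, the Ireland–Claisen rearrangement of small and medium lactone ketene acetals that carry an alkenyl group on the carbinol carbon, and the Cope rearrangement of alpha-allyl beta,gamma-unsaturated esters into conjugation, but none of them has been run on a macrolactone or linked in this way. Neither 14-membered carbocycle arises by joining chain ends: in each shift the six reacting atoms adopt a chair whose para positions C4 and C1 are already tied by the C5–C14 chain (a bicyclo[10.2.2]-type array), so that only a two-atom ring segment is exchanged. C4 of 28 is set as R by the (R)-C1–O centre through a chair with C14 and C5 both equatorial, which also gives the E C1=C15 bond, and C1 of 30 is then set as R by (4R) through a second chair with C5 and C14 equatorial, which at the same time puts C2 trans to C5 across C3=C4 (carboxyl cis to C2, 3Z). The step needs regioselectivity (only C4 of the dienolate stands in a 3,3 relation to C16), a single ketene acetal geometry (from step 14), chair rather than boat topology (the ten-atom tether is long enough to span a chair, unlike the short tethers of small lactones) and C5 rather than CO2TBS equatorial in the Cope chair (the axial site faces the C15 side chain, which the flat ester tolerates better than a CH2 chain). The other 1,5-dienes of ring and side chain could only rearrange uphill to quaternary centres and less substituted alkenes and should remain spectators, and the diene of 28 (alkyl at C15, hydrogen at C3) also fits the pattern accepted by PdCl2(PhCN)2-catalysed Cope rearrangement if heat alone is too slow.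

## Compound list

1 | nerol | CC(C)=CCC/C(C)=C\CO | starting material
2 | neryl bromide | CC(C)=CCC/C(C)=C\CBr | intermediate
3 | 1-(trimethylsilyl)propyne | CC#C[Si](C)(C)C | starting material
4 | 3-lithio-1-(trimethylsilyl)propyne | [Li]CC#C[Si](C)(C)C | intermediate
5 | (Z)-(6,10-dimethylundeca-5,9-dien-1-yn-1-yl)trimethylsilane | C[Si](C)(C)C#CCC/C=C(/C)CCC=C(C)C | intermediate
6 | (Z)-6,10-dimethylundeca-5,9-dien-1-yne | C#CCC/C=C(/C)CCC=C(C)C | intermediate
7 | oxirane | C1CO1 | starting material
8 | dimethyl[(1E,5Z)-2,6,10-trimethylundeca-1,5,9-trien-1-yl]alane | C[Al](C)/C=C(\C)CC/C=C(/C)CCC=C(C)C | intermediate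
9 | lithium butyl(dimethyl)[(1E,5Z)-2,6,10-trimethylundeca-1,5,9-trien-1-yl]alanate | [Li+].CCCC[Al-](C)(C)/C=C(\C)CC/C=C(/C)CCC=C(C)C | intermediate
10 | (3E,7Z)-homofarnesol | OCC/C=C(\C)CC/C=C(/C)CCC=C(C)C | intermediate
11 | (3E,7Z)-homofarnesyl iodide | ICC/C=C(\C)CC/C=C(/C)CCC=C(C)C | intermediate
12 | methyl crotonate | C/C=C/C(=O)OC | starting material
13 | lithium dienolate of methyl crotonate | [Li+].C=CC=C([O-])OC | intermediate
14 | methyl (5E,9Z)-2-ethenyl-6,10,14-trimethylpentadeca-5,9,13-trienoate (C4 epimers) | C=CC(CC/C=C(\C)CC/C=C(/C)CCC=C(C)C)C(=O)OC | intermediate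
15 | terminal bromohydrin of 14 | C=CC(CC/C=C(\C)CC/C=C(/C)CCC(Br)C(C)(C)O)C(=O)OC | intermediate
16 | terminal epoxide of 14 | C=CC(CC/C=C(\C)CC/C=C(/C)CCC1OC1(C)C)C(=O)OC | intermediate
17 | methyl (5E,9Z)-2-ethenyl-6,10-dimethyl-13-oxotrideca-5,9-dienoate | C=CC(CC/C=C(\C)CC/C=C(/C)CCC=O)C(=O)OC | intermediate
18 | 6-methylhept-5-en-2-one | CC(=O)CCC=C(C)C | starting material
19 | kinetic lithium enolate of 18 | [Li+].C=C([O-])CCC=C(C)C | intermediate
20 | 6-methylhepta-1,5-dien-2-yl trifluoromethanesulfonate | C=C(CCC=C(C)C)OS(=O)(=O)C(F)(F)F | intermediate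
21 | methyl (5E,9Z,13R)-2-ethenyl-13-hydroxy-6,10,18-trimethyl-14-methylidenenonadeca-5,9,17-trienoate | C=CC(CC/C=C(\C)CC/C=C(/C)CC[C@@H](O)C(=C)CCC=C(C)C)C(=O)OC | intermediate
22 | trimethylstannyl ester of 23 | C=CC(CC/C=C(\C)CC/C=C(/C)CC[C@@H](O)C(=C)CCC=C(C)C)C(=O)O[Sn](C)(C)C | intermediate
23 | (13R)-seco acid | C=CC(CC/C=C(\C)CC/C=C(/C)CC[C@@H](O)C(=C)CCC=C(C)C)C(=O)O | intermediate
24 | mixed anhydride of 23 with 2-methyl-6-nitrobenzoic acid | C=CC(CC/C=C(\C)CC/C=C(/C)CC[C@@H](O)C(=C)CCC=C(C)C)C(=O)OC(=O)c1c(C)cccc1[N+](=O)[O-] | intermediate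
25 | (6E,10Z,14R)-14-membered macrolactone, isomer of the target | C=C(CCC=C(C)C)[C@H]1CC/C(C)=C\CC/C(C)=C/CCC(C=C)C(=O)O1 | intermediate
26 | potassium dienolate of 25 (C5 trans to ring O) | C=C(CCC=C(C)C)[C@H]1CC/C(C)=C\CC/C(C)=C/CC/C(C=C)=C(/O1)[O-].[K+] | intermediate
27 | TBS dienol ketene acetal of 25 (2E, C5 trans to ring O) | C=C(CCC=C(C)C)[C@H]1CC/C(C)=C\CC/C(C)=C/CC/C(C=C)=C(/O1)O[Si](C)(C)C(C)(C)C | intermediate
28 | tert-butyldimethylsilyl (1R,3E,7Z,11E)-1-ethenyl-7,11-dimethyl-3-(4-methylpent-3-en-1-yl)cyclotetradeca-3,7,11-triene-1-carboxylate | C=C[C@]1(C(=O)O[Si](C)(C)C(C)(C)C)C/C(CCC=C(C)C)=C/CC/C(C)=C\CC/C(C)=C/CC1 | intermediate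
29 | tert-butyldimethylsilyl ester of the target | C=C(CCC=C(C)C)[C@H]1C/C=C(\C(=O)O[Si](C)(C)C(C)(C)C)CC/C=C(\C)CC/C=C(/C)CC1 | intermediate
30 | CNP0269207.1, (1(14)Z,4E,8Z,12R)-5,9-dimethyl-12-(6-methylhepta-1,5-dien-2-yl)cyclotetradeca-1(14),4,8-triene-1-carboxylic acid | C=C(CCC=C(C)C)[C@H]1C/C=C(\C(=O)O)CC/C=C(\C)CC/C=C(/C)CC1 | target

## Step count and risks

Total step count: 15.
Longest linear sequence: 14 steps (steps 1–9 and 11–15, from nerol). Step 10 is a one-step side branch.

**1. Step 15 (Proposed new method).**
- **What may go wrong.** The first shift may leak through a boat or through a minor ketene acetal geometry, which erodes the enantiomeric purity. The second shift may stall at the quaternary stage. It may also run through the chair with the ester equatorial, which reverses both the C3=C4 geometry and the sense at C1.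
- **Fallback (known chemistry throughout).** It sets out from alcohol 10 and ketone 18 and returns to the route at acid 30. C1 is set by an auxiliary-controlled conjugate addition, and the ring is closed at C3=C4 by olefination.
- **Acceptor.** Alcohol 10 is turned with PPh3/NCS into (3E,7Z)-homofarnesyl chloride F1. The operations of steps 7–9 degrade its terminal alkene through the bromohydrin F2 and the epoxide F3 to the chloro aldehyde F4. Masamune–Roush olefination with diethyl [2-(4-benzyl-2-oxo-1,3-oxazolidin-3-yl)-2-oxoethyl]phosphonate of the handedness that leads to (R)-C1 in F9 (LiCl, i-Pr2NEt, MeCN) gives the (E)-N-enoyl oxazolidinone F5.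
- **Nucleophile.** Ketone 18 is condensed with 2,4,6-triisopropylbenzenesulfonohydrazide to the hydrazone F6. A Shapiro reaction (n-BuLi, THF, −78 → 0 °C) gives the alkenyllithium F7, and MgBr2·OEt2 gives the alkenylmagnesium bromide F8.
- **Stereocentre.** CuBr·SMe2-promoted 1,4-addition to the magnesium-chelated imide, anti to the benzyl group, should give the conjugate adduct F9 with (R)-C1.
- **Phosphonate.** LiBH4 gives the primary alcohol F10, TBSCl/imidazole the silyl ether F11, and NaI in acetone (Finkelstein) the iodide F12. Alkylation of the sodium salt of methyl bis(2,2,2-trifluoroethyl)phosphonoacetate (NaH, DMF) gives the alpha-substituted phosphonate F13.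
- **Ring closure.** HF·pyridine frees the hydroxy phosphonate F14, and Dess–Martin periodinane gives the aldehyde phosphonate F15. An intramolecular Still–Gennari olefination (K2CO3, 18-crown-6, toluene, high dilution) closes the 14-membered ring with the ester cis to C2, giving the macrocyclic methyl ester F16. LiOH in aqueous THF–MeOH then gives 30.

**2. Step 14.**
- **What may go wrong.** Enolisation may place C5 cis to the ring oxygen, which reverses the sense of the chirality relay.
- **Fallback.** It sets out from aldehyde 17 and triflate 20 and returns to the route at silyl ester 28. If the cis geometry forms cleanly, it is paired with the mirror-image carbinol rather than corrected.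
- **Sequence.** Step 11 with the antipodal ligand gives the (S)-allylic alcohol ester F17. Steps 12 and 13 carry it through the stannyl ester F18, the (S)-seco acid F19 and the mixed anhydride F20 to the (S)-macrolactone F21. Enolisation through the cis potassium dienolate F22 gives the cis silyl ketene acetal F23. Its chair (C5 axial, C14 equatorial) should lead to the same (4R)-configured 28.

**3. Step 11.**
- **What may go wrong.** The catalyst may show poor facial selectivity, or oxidative addition into the alkenyl triflate may be sluggish.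
- **Fallback.** It sets out from aldehyde 17 and triflate 20 and returns to the route at alcohol 21.
- **Sequence.** The C1–C15 bond is made without induction by the classical Nozaki–Hiyama–Kishi reaction (excess CrCl2, NiCl2 cat., DMF–THF), which gives the carbinol epimer mixture F24. Dess–Martin periodinane gives the alpha-methylene ketone F25. Corey–Bakshi–Shibata reduction ((S)-Me-CBS oxazaborolidine, catecholborane, toluene, −78 °C), with the branched alkenyl group as the large substituent, should give 21.

## Further compounds

F1 | step 15 | (3E,7Z)-homofarnesyl chloride | ClCC/C=C(\C)CC/C=C(/C)CCC=C(C)C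
F2 | step 15 | terminal bromohydrin of F1 | ClCC/C=C(\C)CC/C=C(/C)CCC(Br)C(C)(C)O
F3 | step 15 | terminal epoxide of F1 | ClCC/C=C(\C)CC/C=C(/C)CCC1OC1(C)C
F4 | step 15 | (4Z,8E)-11-chloro-4,8-dimethylundeca-4,8-dienal | ClCC/C=C(\C)CC/C=C(/C)CCC=O
F5 | step 15 | 4-benzyl-3-[(2E,6Z,10E)-13-chloro-6,10-dimethyltrideca-2,6,10-trienoyl]oxazolidin-2-one (one enantiomer; the SMILES of F5 and F9 omit the configuration of the auxiliary) | O=C1OCC(Cc2ccccc2)N1C(=O)/C=C/CC/C(C)=C\CC/C(C)=C/CCCl
F6 | step 15 | 2,4,6-triisopropylbenzenesulfonylhydrazone of 18 | C/C(CCC=C(C)C)=N\NS(=O)(=O)c1c(C(C)C)cc(C(C)C)cc1C(C)C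
F7 | step 15 | (6-methylhepta-1,5-dien-2-yl)lithium | [Li]C(=C)CCC=C(C)C
F8 | step 15 | (6-methylhepta-1,5-dien-2-yl)magnesium bromide | C=C(CCC=C(C)C)[Mg]Br
F9 | step 15 | conjugate adduct, (R) at C1, benzyloxazolidinone imide | O=C1OCC(Cc2ccccc2)N1C(=O)C[C@H](C(=C)CCC=C(C)C)CC/C(C)=C\CC/C(C)=C/CCCl
F10 | step 15 | (R)-chloro alcohol (C3–OH) | OCC[C@H](C(=C)CCC=C(C)C)CC/C(C)=C\CC/C(C)=C/CCCl
F11 | step 15 | TBS ether of F10 | CC(C)(C)[Si](C)(C)OCC[C@H](C(=C)CCC=C(C)C)CC/C(C)=C\CC/C(C)=C/CCCl
F12 | step 15 | C5 iodide, TBS ether | CC(C)(C)[Si](C)(C)OCC[C@H](C(=C)CCC=C(C)C)CC/C(C)=C\CC/C(C)=C/CCI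
F13 | step 15 | alpha-substituted bis(trifluoroethyl)phosphonoacetate, TBS ether | CC(C)(C)[Si](C)(C)OCC[C@H](C(=C)CCC=C(C)C)CC/C(C)=C\CC/C(C)=C/CCC(C(=O)OC)P(=O)(OCC(F)(F)F)OCC(F)(F)F
F14 | step 15 | hydroxy phosphonate | OCC[C@H](C(=C)CCC=C(C)C)CC/C(C)=C\CC/C(C)=C/CCC(C(=O)OC)P(=O)(OCC(F)(F)F)OCC(F)(F)F
F15 | step 15 | aldehyde phosphonate | O=CC[C@H](C(=C)CCC=C(C)C)CC/C(C)=C\CC/C(C)=C/CCC(C(=O)OC)P(=O)(OCC(F)(F)F)OCC(F)(F)F
F16 | step 15 | methyl ester of the target | C=C(CCC=C(C)C)[C@H]1C/C=C(\C(=O)OC)CC/C=C(\C)CC/C=C(/C)CC1
F17 | step 14 | (13S)-allylic alcohol ester | C=CC(CC/C=C(\C)CC/C=C(/C)CC[C@H](O)C(=C)CCC=C(C)C)C(=O)OC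
F18 | step 14 | trimethylstannyl ester of F19 | C=CC(CC/C=C(\C)CC/C=C(/C)CC[C@H](O)C(=C)CCC=C(C)C)C(=O)O[Sn](C)(C)C
F19 | step 14 | (13S)-seco acid | C=CC(CC/C=C(\C)CC/C=C(/C)CC[C@H](O)C(=C)CCC=C(C)C)C(=O)O
F20 | step 14 | mixed anhydride of F19 with 2-methyl-6-nitrobenzoic acid | C=CC(CC/C=C(\C)CC/C=C(/C)CC[C@H](O)C(=C)CCC=C(C)C)C(=O)OC(=O)c1c(C)cccc1[N+](=O)[O-]
F21 | step 14 | (14S)-macrolactone | C=C(CCC=C(C)C)[C@@H]1CC/C(C)=C\CC/C(C)=C/CCC(C=C)C(=O)O1
F22 | step 14 | potassium dienolate of F21 (C5 cis to ring O) | C=C(CCC=C(C)C)[C@@H]1CC/C(C)=C\CC/C(C)=C/CC/C(C=C)=C(\O1)[O-].[K+]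
F23 | step 14 | TBS dienol ketene acetal of F21 (2Z, C5 cis to ring O) | C=C(CCC=C(C)C)[C@@H]1CC/C(C)=C\CC/C(C)=C/CC/C(C=C)=C(\O1)O[Si](C)(C)C(C)(C)C
F24 | step 11 | allylic alcohol ester, C1 epimer mixture | C=CC(CC/C=C(\C)CC/C=C(/C)CCC(O)C(=C)CCC=C(C)C)C(=O)OC
F25 | step 11 | alpha-methylene ketone (C1 ketone) | C=CC(CC/C=C(\C)CC/C=C(/C)CCC(=O)C(=C)CCC=C(C)C)C(=O)OC
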